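## Structural features

Atom numbers follow the heavy atoms of the target SMILES in order: C1 (exocyclic CH2), C2, C3 (C=O), O4, O5, C6, C7, O8, C9, C10 (methyl), C11–C13, C14, C15 (methyl), O16, C17, C18, C19, C20, C21 (methyl), O22, C23, C24, C25. The target is a cembranolide: a fourteen-membered carbocycle (ring A: C6, C7, C9, C11–C14, C17–C20, C23–C25) cis-fused through C6 and C25 to an α-methylene-γ-butyrolactone (ring B: C2, C3, O5, C6, C25), and it carries a trans-trisubstituted oxirane (ring C: C20, O22, C23). Four contiguous stereocentres run C25(S)–C6(R)–C7(R)–C9(S): the ring-fusion hydrogens are cis, the oxygens on C6 and C7 are syn, and the C7 hydroxyl is syn to the C9 methyl. C14 (S, tertiary allylic alcohol) and the oxirane pair C20(R)/C23(R) are remote from that array and from each other, and a Z alkene (C17=C18) sits between them. The fragile groups are the exocyclic enoate C1=C2 (a Michael acceptor that can migrate into ring B under base or Pd–H), the oxirane next to a tertiary allylic alcohol (transannular opening under acid) and the skipped C17–C23 unsaturation. The real difficulty is to close ring A and to place C14, the oxirane and the alkene geometries correctly with respect to the C25–C9 array, with no resident group that relays stereochemistry across the ring. The key step uses the fact that, once ring C is read as an E alkene, C21–C20=C23–C24 and the ring-B alkene C2=C25 form a methyl-branched 1,4-diene: methylmetalation of a terminal alkyne gives C20–C21 with fixed geometry, and allylic coupling gives C23–C24.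

## Logic of the disconnections

29 ⇒ 28. The C20–O22 and C23–O22 bonds of ring C are cut. The oxirane is the most acid-sensitive unit and records only the E geometry of a trisubstituted alkene, so two stereocentres disappear. The forward step must pick C20=C23 over C17=C18 and C1=C2 and must choose one face.

28 ⇒ 27. The O8–H and O16–H bonds are exchanged for O–Si bonds. Both hydroxyls have to be masked during enolate, organoaluminium and radical chemistry. The forward step needs a desilylation that spares the enoate and the tertiary allylic alcohol.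

27 ⇒ 24. The C1=C2 bond is cut. The exocyclic enoate would not survive semi-hydrogenation or nucleophilic bases, so it is introduced after all reductions. The forward step needs clean enolisation at C2, the only acidic position.

24 ⇒ 23. The Z alkene C17=C18 is traced to an alkyne. The alkyne gives a carbon nucleophile for ring closure and fixes the Z geometry by syn hydrogenation. The forward step must stop at the alkene and leave C20=C23 alone.

23 ⇒ 21 (through 22). The ring bond C18–C19 is cut. It is the one bond of ring A that joins an sp carbon to an allylic carbon, and it is not next to a stereocentre. This opens ring A to an acyclic terminal alkyne with an allylic bromide. The forward step needs high dilution and SN2 rather than SN2′ attack.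

21 ⇒ 20 ⇒ 19. C19–Br goes back to C19–OH, and C18–H back to C18–Si. The silyl cap is needed while organoaluminium reagents are present. It has to come off before the bromide is made, because the allylic bromide would not tolerate methanolysis conditions.

19 ⇒ 18. Unsaturation C2=C25 is reintroduced, which removes the C25 stereocentre. The butenolide makes C24 an allylic position and gives a planar carbon whose faces are distinguished by the C6 side chain. The forward step needs hydride delivery anti to that side chain.

18 ⇒ 14 + 15 + 16 (through 17). C23–C24 and C20–C21 are cut. The C19–C24 arm becomes a three-carbon alkyne, a methyl donor and an allylic bromide, and the E geometry becomes a consequence of syn carbometalation. 14 and 18 have the same configuration as 29 at C6 (R), C7 (R), C9 (S) and C14 (S). The forward step needs an alkenylmetal that couples at C24 without touching the lactone or the silyl-capped alkyne.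

14 ⇒ 13. C24–Br goes back to C24–H. The methyl group on the butenolide is the cheapest precursor of the allylic electrophile. The forward step needs a radical bromination that prefers the methyl group to C6–H.

13 ⇒ 12. The O8–Si bond is removed to expose the aldol hydroxyl.

12 ⇒ 9 + 11. C6–C7 is cut as a vinylogous aldol. This separates the whole C7–C18 chain from a five-carbon furan and creates C6 and C7 together. The forward step needs syn (threo) addition and Felkin control from C9.

11 ⇒ 10. The O–Si bond of the silyloxyfuran is cut, which leads to the commercial butenolide.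

9 ⇒ 8. The C7=O group is traced to a vinyl group with one extra carbon. The epimerisable α-methyl aldehyde stays masked until it is needed. The forward step needs cleavage of the alkene in the presence of the silyl alkyne.

8 ⇒ 7 ⇒ 6. The C18–Si and O16–Si bonds are removed.

6 ⇒ 5. C17≡C18 is cut by one-carbon homologation logic, which leaves an aldehyde at C17. The forward step needs a base-tolerant aldehyde, and 5 has no α-hydrogen.

5 ⇒ 4. The aldehyde is traced to the primary alcohol of a 1,2-diol.

4 ⇒ 3. C13–H goes back to C13–O of an epoxy alcohol. The tertiary carbinol C14 is thereby derived from an epoxide whose C14–O bond is never broken. The forward step needs hydride attack at the less substituted carbon.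

3 ⇒ 2. The oxirane is traced to an E allylic alcohol, so C14 is set by a reagent-controlled epoxidation.

2 ⇒ 1. The allylic C–O bond is removed, which leaves a terpene diene that already holds C9 and all carbons from C7 to C17.

## Other disconnections considered

Alternative 1: The cut removes the lactone carbonyl carbon C3 (bonds C3–O5 and C2–C3), which leaves the macrocyclic homopropargylic alcohol A2 with the C6 hydroxyl cis to a C25 ethynyl group. In the forward step divalent palladium (PdCl2, PPh3, SnCl2) under CO would form an alkoxycarbonyl-palladium species at O5, add it across the alkyne and protonate, giving A1, the C7 p-methoxybenzyl ether of 28.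
- In its favour: ring B and the exocyclic methylene arise in one late, nearly neutral operation from carbon monoxide, and the sensitive enoate never has to pass through earlier steps. On the count of steps for ring B this is better than the chosen plan, which spends steps 9, 14 and 19 on it. The ring-forming event cannot give a wrong configuration, which is also a point for the alternative.
- Against it: the stereochemical problem is moved, not solved. C25 must already be a defined propargylic stereocentre cis to O5 inside ring A, and ring A must be closed by some other reaction. The Lewis acidic tin and palladium salts meet a tertiary allylic alcohol. Oxidative removal of the benzyl ether from A1 has to spare the doubly allylic C19.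
- Comparison: the endgame is the same (A1 and 28 differ only in the ether, so the epoxidation problem is equal). The mechanism is stereochemically neutral, where the chosen plan relies on substrate-controlled hydride delivery at C25. The overall step count is probably no lower, because the E alkene and the macrocycle still have to be made, most naturally by the same carbometalation.

Alternative 2: The cut is C12–C13. An α-sulfonyl carbanion at C12 in the acyclic epoxy sulfone A4 would open the terminal 2,2-disubstituted epoxide at its CH2 group. In the forward step LiN(i-Pr)2 deprotonates the sulfone and the carbanion closes ring A in an exo mode, giving the macrocyclic hydroxy sulfone A3 as C12 epimers.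
- In its favour: the ring closes at a carbon whose configuration is irrelevant after desulfonylation. C14 is carried in the epoxide. The C6/C7 diol is locked as an acetonide, which can come from a reagent-controlled dihydroxylation, and that is better than the substrate-controlled aldol of step 10. The exocyclic methylene carbon is already in place, and no semi-hydrogenation is needed after ring closure.
- Against it: the electrophilic CH2 is neopentyl-like and slow for a fourteen-membered closure. A lithium amide meets the doubly allylic C19 hydrogens. After A3 there remain reductive desulfonylation, acetonide and silyl cleavage, oxidation of the allylic alcohol to the acid level, lactonisation onto O5 and the epoxidation.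
- Comparison: both plans close ring A by an sp3 C–C bond remote from stereocentres (equal). The chosen plan closes under carbonate and a monovalent copper salt, which is milder than an amide base, and needs four steps after closure where the alternative needs at least six. The epoxidation at the end is the same problem in both.

Alternative 3: The cut is C6–C7 made intramolecularly. The seco aldehyde A6 carries a 2-silyloxyfuran joined through C24. In the forward step BF3·OEt2 activates the C7 aldehyde and the furan γ-carbon attacks, which closes ring A and forms the ring-fused butenolide A5 with C6 and C7 set.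
- In its favour: it is the most convergent option. One step makes ring A, the butenolide of ring B and two stereocentres, and C7 needs no protecting group. It forms the same bond as step 10, so the reaction type is equally well founded. On step count it is better than the chosen plan, since the copper-mediated closure and the steps that prepare it fall away.
- Against it: the syn and Felkin preferences of the open-chain aldol need not hold in a macrocyclic transition state. A Lewis acid at high dilution meets a tertiary allylic silyl ether and an electron-rich furan. The later conjugate reduction of A5 would take place inside ring A, where ring conformation decides the face, and not the freely rotating C6 side chain that step 14 relies on.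
- Comparison: the structural endgame is the same (reduction, methylenation, desilylation, epoxidation). The alternative is shorter. The chosen plan is more predictable at C6, C7 and C25, and A6 would still need the E-alkene-forming carbometalation to be assembled.

Key step: step 13

Remark on the chemistry: 1 is assumed to be purchasable as the (3S) enantiomer (the diene of the (S)-citronellal series); its vinyl group is the latent C7 aldehyde.

## Route

Step 1
Reactants: 1 (3S)-3,7-dimethylocta-1,6-diene
Product: 2 (2E,6S)-2,6-dimethylocta-2,7-dien-1-ol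
Conditions: SeO2 (cat.), t-BuOOH, salicylic acid (cat.), CH2Cl2, 0 °C to rt
Reagents that add atoms: selenium dioxide, O=[Se]=O (oxygen carrier); tert-butyl hydroperoxide, CC(C)(C)OO (terminal oxidant)
Why: Riley-type allylic oxidation (ene reaction, then [2,3]-sigmatropic shift) attacks the electron-rich trisubstituted alkene at its E methyl group and leaves the monosubstituted vinyl group; the sigmatropic step gives the E allylic alcohol, and the reaction is stopped short of full conversion to limit enal formation.

Step 2
Reactants: 2 (2E,6S)-2,6-dimethylocta-2,7-dien-1-ol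
Product: 3 [(2R,3R)-2-methyl-3-[(3S)-3-methylpent-4-en-1-yl]oxiran-2-yl]methanol
Conditions: Ti(OiPr)4 (cat.), D-(−)-diethyl tartrate (cat.), t-BuOOH, 4 Å MS, CH2Cl2, −20 °C
Reagents that add atoms: tert-butyl hydroperoxide, CC(C)(C)OO
Why: Sharpless asymmetric epoxidation; with (E)-2-methylalk-2-en-1-ols the D-tartrate ester gives the (2R,3R) epoxide (the L ester gives 2S,3S), which fixes the future C14; the vinyl group has no directing hydroxyl and is not touched.

Step 3
Reactants: 3 [(2R,3R)-2-methyl-3-[(3S)-3-methylpent-4-en-1-yl]oxiran-2-yl]methanol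
Product: 4 (2S,6S)-2,6-dimethyloct-7-ene-1,2-diol
Conditions: LiAlH4, THF, 0 °C to rt; H2O work-up
Reagents that add atoms: none
Why: SN2 hydride opening of a 2,3-epoxy alcohol at the less substituted carbon (future C13); the C14–O bond is not broken, so the carbinol keeps its spatial arrangement and the descriptor changes from R to S only through the change in priorities.

Step 4
Reactants: 4 (2S,6S)-2,6-dimethyloct-7-ene-1,2-diol
Product: 5 (2S,6S)-2-hydroxy-2,6-dimethyloct-7-enal
Conditions: SO3·pyridine, DMSO, i-Pr2NEt, CH2Cl2, 0 °C
Reagents that add atoms: none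
Why: Parikh–Doering oxidation; only the primary hydroxyl can be oxidised, and the cold, non-acidic conditions should avoid dimerisation or α-ketol shift of the hydroxy aldehyde, which is used crude.

Step 5
Reactants: 5 (2S,6S)-2-hydroxy-2,6-dimethyloct-7-enal
Product: 6 (3S,7S)-3,7-dimethylnon-8-en-1-yn-3-ol
Conditions: MeC(O)C(N2)P(O)(OMe)2, K2CO3, MeOH, 0 °C to rt
Reagents that add atoms: dimethyl (1-diazo-2-oxopropyl)phosphonate, COP(=O)(OC)C(=[N+]=[N-])C(C)=O
Why: Seyferth–Gilbert homologation with the Ohira–Bestmann reagent turns the aldehyde into the terminal alkyne C17≡C18; the aldehyde has no α-hydrogen, so basic methanol cannot epimerise C14, and free hydroxyl groups are tolerated.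

Step 6
Reactants: 6 (3S,7S)-3,7-dimethylnon-8-en-1-yn-3-ol
Product: 7 triethyl{[(3S,7S)-3,7-dimethylnon-8-en-1-yn-3-yl]oxy}silane
Conditions: Et3SiOTf, 2,6-lutidine, CH2Cl2, −78 to 0 °C
Reagents that add atoms: triethylsilyl trifluoromethanesulfonate, CC[Si](CC)(CC)OS(=O)(=O)C(F)(F)F
Why: Silyl triflates silylate hindered tertiary alcohols where silyl chlorides fail; the triethylsilyl ether masks O16 through the Lewis acid, radical and organoaluminium steps.

Step 7
Reactants: 7 triethyl{[(3S,7S)-3,7-dimethylnon-8-en-1-yn-3-yl]oxy}silane
Product: 8 triethyl{[(3S,7S)-3,7-dimethyl-1-(trimethylsilyl)non-8-en-1-yn-3-yl]oxy}silane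
Conditions: n-BuLi, THF, −78 °C; Me3SiCl, −78 °C to rt
Reagents that add atoms: chlorotrimethylsilane, C[Si](C)(C)Cl
Why: Deprotonation of the terminal alkyne and C-silylation of the acetylide; the cap keeps C17≡C18 out of the later carboalumination and radical steps.

Step 8
Reactants: 8 triethyl{[(3S,7S)-3,7-dimethyl-1-(trimethylsilyl)non-8-en-1-yn-3-yl]oxy}silane
Product: 9 (2S,6S)-2,6-dimethyl-6-(triethylsilyloxy)-8-(trimethylsilyl)oct-7-ynal
Conditions: O3, CH2Cl2, −78 °C (to first persistent blue); PPh3, −78 °C to rt
Reagents that add atoms: ozone, [O-][O+]=O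
Why: Ozonolysis with reductive work-up; the vinyl group reacts far faster than the hindered silyl-capped alkyne, and the base-free work-up gives the α-methyl aldehyde (C7) without epimerising C9.

Step 9
Reactants: 10 4-methylfuran-2(5H)-one
Product: 11 tert-butyldimethyl[(4-methylfuran-2-yl)oxy]silane
Conditions: t-BuMe2SiOTf, Et3N, CH2Cl2, 0 °C
Reagents that add atoms: tert-butyldimethylsilyl trifluoromethanesulfonate, CC(C)(C)[Si](C)(C)OS(=O)(=O)C(F)(F)F
Why: Soft enolisation of the butenolide and O-silylation give the aromatic 2-silyloxyfuran, the standard donor for vinylogous Mukaiyama aldol reactions.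

Step 10
Reactants: 9 (2S,6S)-2,6-dimethyl-6-(triethylsilyloxy)-8-(trimethylsilyl)oct-7-ynal; 11 tert-butyldimethyl[(4-methylfuran-2-yl)oxy]silane
Product: 12 (5R)-5-[(1R,2S,6S)-1-hydroxy-2,6-dimethyl-6-(triethylsilyloxy)-8-(trimethylsilyl)oct-7-yn-1-yl]-4-methylfuran-2(5H)-one
Conditions: BF3·OEt2, CH2Cl2, −78 °C; aqueous work-up
Reagents that add atoms: none
Why: Vinylogous Mukaiyama aldol through an open transition state, with attack from the furan γ-carbon forming C6–C7; BF3-promoted additions of 2-silyloxyfurans favour the syn (threo) C6/C7 relationship, and Felkin–Anh attack on the α-methyl aldehyde places the C7 oxygen syn to the C9 methyl, so C6 (R) and C7 (R) are set by the C9 centre.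

Step 11
Reactants: 12 (5R)-5-[(1R,2S,6S)-1-hydroxy-2,6-dimethyl-6-(triethylsilyloxy)-8-(trimethylsilyl)oct-7-yn-1-yl]-4-methylfuran-2(5H)-one
Product: 13 (5R)-5-[(1R,2S,6S)-1-(tert-butyldimethylsilyloxy)-2,6-dimethyl-6-(triethylsilyloxy)-8-(trimethylsilyl)oct-7-yn-1-yl]-4-methylfuran-2(5H)-one
Conditions: t-BuMe2SiOTf, 2,6-lutidine, CH2Cl2, −78 to 0 °C
Reagents that add atoms: tert-butyldimethylsilyl trifluoromethanesulfonate, CC(C)(C)[Si](C)(C)OS(=O)(=O)C(F)(F)F
Why: O-silylation of the hindered secondary alcohol; 2,6-lutidine at low temperature is too weak a base to convert the butenolide into a silyloxyfuran, so C6 is not planarised.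

Step 12
Reactants: 13 (5R)-5-[(1R,2S,6S)-1-(tert-butyldimethylsilyloxy)-2,6-dimethyl-6-(triethylsilyloxy)-8-(trimethylsilyl)oct-7-yn-1-yl]-4-methylfuran-2(5H)-one
Product: 14 (5R)-4-(bromomethyl)-5-[(1R,2S,6S)-1-(tert-butyldimethylsilyloxy)-2,6-dimethyl-6-(triethylsilyloxy)-8-(trimethylsilyl)oct-7-yn-1-yl]furan-2(5H)-one
Conditions: NBS, AIBN (cat.), PhCF3, 80 °C
Reagents that add atoms: N-bromosuccinimide, O=C1CCC(=O)N1Br
Why: Wohl–Ziegler bromination; hydrogen abstraction from the C24 methyl gives a radical delocalised over C25, C2 and the carbonyl, as in the known bromination of 4-methylbutenolides, while the competing tertiary C6–H is screened by the C7 silyloxy branch and the quaternary C14 leaves no propargylic hydrogen.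

Step 13
Reactants: 14 (5R)-4-(bromomethyl)-5-[(1R,2S,6S)-1-(tert-butyldimethylsilyloxy)-2,6-dimethyl-6-(triethylsilyloxy)-8-(trimethylsilyl)oct-7-yn-1-yl]furan-2(5H)-one; 15 prop-2-yn-1-ol; 16 trimethylaluminium
Product: 18 (5R)-5-[(1R,2S,6S)-1-(tert-butyldimethylsilyloxy)-2,6-dimethyl-6-(triethylsilyloxy)-8-(trimethylsilyl)oct-7-yn-1-yl]-4-[(2E)-4-hydroxy-3-methylbut-2-en-1-yl]furan-2(5H)-one, via (E)-alkenylalane 17 (not isolated)
Conditions: 15, AlMe3 (3 equiv), Cp2ZrCl2 (0.25 equiv), CH2Cl2, 0 °C to rt; volatiles removed in vacuo; then 14, Pd(PPh3)4 (5 mol%), THF, 0 °C to rt; aq. KNaC4H4O6 work-up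
Reagents that add atoms: trimethylaluminium, C[Al](C)C (compound 16, supplies C21)
Why: Cp2ZrCl2 and AlMe3 generate a methylzirconium species that adds syn across the terminal alkyne of the aluminium alkoxide of 15, with methyl on the internal carbon (C20–C21) and metal on the terminal carbon, and transmetalation to aluminium gives 17 with aluminium cis to the new methyl group. Zerovalent palladium then adds oxidatively to the allylic C24–Br bond of 14, the alkenyl group passes from aluminium to palladium with retention, and reductive elimination at the CH2 terminus forms C23–C24. The closest known reaction type is the zirconium-catalysed methylalumination of terminal alkynes followed by palladium-catalysed coupling of the alkenylalane with an allylic halide, for which prop-2-yn-1-ol is a standard substrate. No ring is closed and no stereocentre is formed; the one stereo-element created is the E geometry of C20=C23 (C19 trans to C24), fixed by the syn addition and the stereoretentive coupling. The step needs methyl delivery to the internal alkyne carbon (secured by the terminal alkyne), coupling at C24 and not at C2 of the allyl system (attack at C2 would break the conjugation with the lactone), and transfer of alkenyl in preference to methyl (alkenyl migrates faster, and free AlMe3 is stripped off before 14 is added). The silyl-capped internal alkyne of 14 is inert to carboalumination under these conditions, and C6, C7, C9 and C14 are not touched because the coupling runs at or below room temperature, where the aluminium alkoxide should not enolise the butenolide.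

Step 14
Reactants: 18 (5R)-5-[(1R,2S,6S)-1-(tert-butyldimethylsilyloxy)-2,6-dimethyl-6-(triethylsilyloxy)-8-(trimethylsilyl)oct-7-yn-1-yl]-4-[(2E)-4-hydroxy-3-methylbut-2-en-1-yl]furan-2(5H)-one
Product: 19 (4S,5R)-5-[(1R,2S,6S)-1-(tert-butyldimethylsilyloxy)-2,6-dimethyl-6-(triethylsilyloxy)-8-(trimethylsilyl)oct-7-yn-1-yl]-4-[(2E)-4-hydroxy-3-methylbut-2-en-1-yl]oxolan-2-one
Conditions: [(Ph3P)CuH]6, H2O, degassed toluene/THF, rt
Reagents that add atoms: none
Why: Conjugate reduction of the unsaturated lactone by the Cu–H reagent; hydride reaches C25 from the face opposite the bulky C6 side chain and the copper enolate is protonated at C2, giving the cis-4,5-disubstituted lactone (C25 S), as in hydrogenations of 4,5-disubstituted butenolides, while the isolated alkene, the silyl alkyne and the free hydroxyl are inert to this reagent.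

Step 15
Reactants: 19 (4S,5R)-5-[(1R,2S,6S)-1-(tert-butyldimethylsilyloxy)-2,6-dimethyl-6-(triethylsilyloxy)-8-(trimethylsilyl)oct-7-yn-1-yl]-4-[(2E)-4-hydroxy-3-methylbut-2-en-1-yl]oxolan-2-one
Product: 20 (4S,5R)-5-[(1R,2S,6S)-1-(tert-butyldimethylsilyloxy)-2,6-dimethyl-6-(triethylsilyloxy)oct-7-yn-1-yl]-4-[(2E)-4-hydroxy-3-methylbut-2-en-1-yl]oxolan-2-one
Conditions: K2CO3 (cat.), MeOH, 0 °C; pH 5 buffer work-up
Reagents that add atoms: none
Why: Methanolysis of the alkynyl C–Si bond, which is much faster than cleavage of the O-silyl ethers; the saturated lactone has no epimerisable α-centre, and any ring-opened hydroxy ester should reclose on the mildly acidic work-up.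

Step 16
Reactants: 20 (4S,5R)-5-[(1R,2S,6S)-1-(tert-butyldimethylsilyloxy)-2,6-dimethyl-6-(triethylsilyloxy)oct-7-yn-1-yl]-4-[(2E)-4-hydroxy-3-methylbut-2-en-1-yl]oxolan-2-one
Product: 21 (4S,5R)-4-[(2E)-4-bromo-3-methylbut-2-en-1-yl]-5-[(1R,2S,6S)-1-(tert-butyldimethylsilyloxy)-2,6-dimethyl-6-(triethylsilyloxy)oct-7-yn-1-yl]oxolan-2-one
Conditions: CBr4, PPh3, CH2Cl2, 0 °C
Reagents that add atoms: carbon tetrabromide, BrC(Br)(Br)Br
Why: Appel reaction; the primary allylic alcohol is displaced by SN2 through its alkoxyphosphonium salt, so the E alkene keeps its position and geometry, and the neutral conditions spare the lactone, silyl ethers and terminal alkyne.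

Step 17
Reactants: 21 (4S,5R)-4-[(2E)-4-bromo-3-methylbut-2-en-1-yl]-5-[(1R,2S,6S)-1-(tert-butyldimethylsilyloxy)-2,6-dimethyl-6-(triethylsilyloxy)oct-7-yn-1-yl]oxolan-2-one
Product: 23 bis-silyl enyne lactone with ring A closed (C17≡C18; 20E; C6 R; C7 R; C9 S; C14 S; C25 S), via copper acetylide 22 (not isolated)
Conditions: CuI (1 equiv), Cs2CO3, degassed DMF, rt, syringe-pump addition (final about 1 mM)
Reagents that add atoms: none
Why: Copper-mediated alkynyl–allyl coupling; carbonate and CuI turn the terminal alkyne into its copper acetylide, which displaces the primary allylic bromide at C19 (SN2 rather than attack at the more hindered C23) to form C18–C19, and high dilution favours the fourteen-membered ring over oligomers; no stereocentre is involved.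

Step 18
Reactants: 23 bis-silyl enyne lactone with ring A closed
Product: 24 bis-silyl (17Z,20E)-diene lactone with saturated ring B (C6 R; C7 R; C9 S; C14 S; C25 S)
Conditions: H2 (1 atm), Pd/CaCO3 (Pb(OAc)2-poisoned), quinoline, EtOAc, rt
Reagents that add atoms: none
Why: Lindlar semi-hydrogenation adds hydrogen syn to the alkyne and stops at the Z alkene C17=C18; the trisubstituted alkene and the saturated lactone are inert, and the exocyclic methylene is not yet present, so it cannot be reduced or isomerised here.

Step 19
Reactants: 24 bis-silyl (17Z,20E)-diene lactone with saturated ring B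
Product: 27 bis-silyl α-methylene lactone (C1=C2; 17Z; 20E), via Mannich base 25 (not isolated), via methiodide 26 (not isolated)
Conditions: LiN(i-Pr)2, THF, −78 °C; CH2=NMe2+ I−, −78 °C to rt; MeI, MeOH, rt; aq. NaHCO3, CH2Cl2
Reagents that add atoms: N,N-dimethylmethyleneiminium iodide, C=[N+](C)C.[I-] (supplies C1); iodomethane, CI (its methyl is carried only by 26 and leaves as trimethylamine)
Why: The lactone enolate, which can form only at C2, undergoes a Mannich reaction with the iminium salt; quaternisation and base-induced elimination of trimethylamine then give the exocyclic methylene, C25 is not acidic, and the doubly allylic C19 is far less acidic than C2.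

Step 20
Reactants: 27 bis-silyl α-methylene lactone
Product: 28 (17Z,20E)-diene diol with α-methylene lactone (C6 R; C7 R; C9 S; C14 S; C25 S)
Conditions: HF·pyridine, pyridine, THF, 0 °C to rt
Reagents that add atoms: none
Why: Buffered fluoride cleaves both the tertiary triethylsilyl and the hindered secondary tert-butyldimethylsilyl ether; the enoate is stable to these weakly acidic conditions, and the desilylation is placed before epoxidation so that no oxirane is exposed to fluoride or acid.

Step 21
Reactants: 28 (17Z,20E)-diene diol with α-methylene lactone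
Product: 29 target epoxide (C6 R; C7 R; C9 S; C14 S; C20 R; C23 R; C25 S; 17Z)
Conditions: D-fructose-derived Shi ketone (1,2:4,5-di-O-isopropylidene-β-D-erythro-hexo-2,3-diulo-2,6-pyranose), KHSO5 (as 2KHSO5·KHSO4·K2SO4), K2CO3, Bu4NHSO4, Na2B4O7/Na2EDTA buffer, MeCN/CH2(OMe)2/H2O, 0 °C
Reagents that add atoms: potassium peroxymonosulfate, [K+].[O-]S(=O)(=O)OO
Why: Shi asymmetric epoxidation; the chiral dioxirane is electrophilic and should prefer the electron-rich E-trisubstituted alkene C20=C23 to the Z-disubstituted alkene (a poor substrate for this ketone) and to the electron-poor methylene, and the spiro transition state of the D-fructose-derived ketone gives the (R,R) epoxide with E-trisubstituted alkenes of this substitution pattern, which corresponds to C20 R and C23 R.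

## Compound list

1 | (3S)-3,7-dimethylocta-1,6-diene | C=C[C@@H](C)CCC=C(C)C | starting material
2 | (2E,6S)-2,6-dimethylocta-2,7-dien-1-ol | C=C[C@@H](C)CC/C=C(\C)CO | intermediate
3 | [(2R,3R)-2-methyl-3-[(3S)-3-methylpent-4-en-1-yl]oxiran-2-yl]methanol | C=C[C@@H](C)CC[C@H]1O[C@]1(C)CO | intermediate
4 | (2S,6S)-2,6-dimethyloct-7-ene-1,2-diol | C=C[C@@H](C)CCC[C@](C)(O)CO | intermediate
5 | (2S,6S)-2-hydroxy-2,6-dimethyloct-7-enal | C=C[C@@H](C)CCC[C@](C)(O)C=O | intermediate
6 | (3S,7S)-3,7-dimethylnon-8-en-1-yn-3-ol | C=C[C@@H](C)CCC[C@](C)(O)C#C | intermediate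
7 | triethyl{[(3S,7S)-3,7-dimethylnon-8-en-1-yn-3-yl]oxy}silane | C=C[C@@H](C)CCC[C@](C)(O[Si](CC)(CC)CC)C#C | intermediate
8 | triethyl{[(3S,7S)-3,7-dimethyl-1-(trimethylsilyl)non-8-en-1-yn-3-yl]oxy}silane | C=C[C@@H](C)CCC[C@](C)(O[Si](CC)(CC)CC)C#C[Si](C)(C)C | intermediate
9 | (2S,6S)-2,6-dimethyl-6-(triethylsilyloxy)-8-(trimethylsilyl)oct-7-ynal | O=C[C@@H](C)CCC[C@](C)(O[Si](CC)(CC)CC)C#C[Si](C)(C)C | intermediate
10 | 4-methylfuran-2(5H)-one | CC1=CC(=O)OC1 | starting material
11 | tert-butyldimethyl[(4-methylfuran-2-yl)oxy]silane | Cc1coc(O[Si](C)(C)C(C)(C)C)c1 | intermediate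
12 | (5R)-5-[(1R,2S,6S)-1-hydroxy-2,6-dimethyl-6-(triethylsilyloxy)-8-(trimethylsilyl)oct-7-yn-1-yl]-4-methylfuran-2(5H)-one | O=C1O[C@@H]([C@H](O)[C@@H](C)CCC[C@](C)(O[Si](CC)(CC)CC)C#C[Si](C)(C)C)C(C)=C1 | intermediate
13 | (5R)-5-[(1R,2S,6S)-1-(tert-butyldimethylsilyloxy)-2,6-dimethyl-6-(triethylsilyloxy)-8-(trimethylsilyl)oct-7-yn-1-yl]-4-methylfuran-2(5H)-one | O=C1O[C@@H]([C@H](O[Si](C)(C)C(C)(C)C)[C@@H](C)CCC[C@](C)(O[Si](CC)(CC)CC)C#C[Si](C)(C)C)C(C)=C1 | intermediate
14 | (5R)-4-(bromomethyl)-5-[(1R,2S,6S)-1-(tert-butyldimethylsilyloxy)-2,6-dimethyl-6-(triethylsilyloxy)-8-(trimethylsilyl)oct-7-yn-1-yl]furan-2(5H)-one | O=C1O[C@@H]([C@H](O[Si](C)(C)C(C)(C)C)[C@@H](C)CCC[C@](C)(O[Si](CC)(CC)CC)C#C[Si](C)(C)C)C(CBr)=C1 | intermediate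
15 | prop-2-yn-1-ol | C#CCO | starting material
16 | trimethylaluminium | C[Al](C)C | starting material
17 | dimethyl[(1E)-3-[(dimethylalumanyl)oxy]-2-methylprop-1-en-1-yl]alumane | C[Al](C)/C=C(\C)CO[Al](C)C | intermediate
18 | (5R)-5-[(1R,2S,6S)-1-(tert-butyldimethylsilyloxy)-2,6-dimethyl-6-(triethylsilyloxy)-8-(trimethylsilyl)oct-7-yn-1-yl]-4-[(2E)-4-hydroxy-3-methylbut-2-en-1-yl]furan-2(5H)-one | O=C1O[C@@H]([C@H](O[Si](C)(C)C(C)(C)C)[C@@H](C)CCC[C@](C)(O[Si](CC)(CC)CC)C#C[Si](C)(C)C)C(C/C=C(\C)CO)=C1 | intermediate
19 | (4S,5R)-5-[(1R,2S,6S)-1-(tert-butyldimethylsilyloxy)-2,6-dimethyl-6-(triethylsilyloxy)-8-(trimethylsilyl)oct-7-yn-1-yl]-4-[(2E)-4-hydroxy-3-methylbut-2-en-1-yl]oxolan-2-one | O=C1O[C@@H]([C@H](O[Si](C)(C)C(C)(C)C)[C@@H](C)CCC[C@](C)(O[Si](CC)(CC)CC)C#C[Si](C)(C)C)[C@@H](C/C=C(\C)CO)C1 | intermediate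
20 | (4S,5R)-5-[(1R,2S,6S)-1-(tert-butyldimethylsilyloxy)-2,6-dimethyl-6-(triethylsilyloxy)oct-7-yn-1-yl]-4-[(2E)-4-hydroxy-3-methylbut-2-en-1-yl]oxolan-2-one | O=C1O[C@@H]([C@H](O[Si](C)(C)C(C)(C)C)[C@@H](C)CCC[C@](C)(O[Si](CC)(CC)CC)C#C)[C@@H](C/C=C(\C)CO)C1 | intermediate
21 | (4S,5R)-4-[(2E)-4-bromo-3-methylbut-2-en-1-yl]-5-[(1R,2S,6S)-1-(tert-butyldimethylsilyloxy)-2,6-dimethyl-6-(triethylsilyloxy)oct-7-yn-1-yl]oxolan-2-one | O=C1O[C@@H]([C@H](O[Si](C)(C)C(C)(C)C)[C@@H](C)CCC[C@](C)(O[Si](CC)(CC)CC)C#C)[C@@H](C/C=C(\C)CBr)C1 | intermediate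
22 | copper acetylide of 21 (monovalent copper on C18) | O=C1O[C@@H]([C@H](O[Si](C)(C)C(C)(C)C)[C@@H](C)CCC[C@](C)(O[Si](CC)(CC)CC)C#C[Cu])[C@@H](C/C=C(\C)CBr)C1 | intermediate
23 | bicyclic enyne lactone: ring A closed, C17≡C18, (20E)-alkene, saturated ring B, C7 tert-butyldimethylsilyl ether, C14 triethylsilyl ether; C6 R, C7 R, C9 S, C14 S, C25 S | O=C1O[C@H]2[C@H](O[Si](C)(C)C(C)(C)C)[C@@H](C)CCC[C@](C)(O[Si](CC)(CC)CC)C#CC/C(C)=C/C[C@H]2C1 | intermediate
24 | bicyclic (17Z,20E)-diene lactone: saturated ring B, C7 tert-butyldimethylsilyl ether, C14 triethylsilyl ether; C6 R, C7 R, C9 S, C14 S, C25 S | O=C1O[C@H]2[C@H](O[Si](C)(C)C(C)(C)C)[C@@H](C)CCC[C@](C)(O[Si](CC)(CC)CC)/C=C\C/C(C)=C/C[C@H]2C1 | intermediate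
25 | Mannich base: 24 with a dimethylaminomethyl group on C2 (C2 epimers) | O=C1O[C@H]2[C@H](O[Si](C)(C)C(C)(C)C)[C@@H](C)CCC[C@](C)(O[Si](CC)(CC)CC)/C=C\C/C(C)=C/C[C@H]2C1CN(C)C | intermediate
26 | methiodide of 25 (trimethylammoniomethyl on C2, iodide) | O=C1O[C@H]2[C@H](O[Si](C)(C)C(C)(C)C)[C@@H](C)CCC[C@](C)(O[Si](CC)(CC)CC)/C=C\C/C(C)=C/C[C@H]2C1C[N+](C)(C)C.[I-] | intermediate
27 | bis-silyl α-methylene lactone: C1=C2, (17Z,20E)-diene, C7 tert-butyldimethylsilyl ether, C14 triethylsilyl ether; C6 R, C7 R, C9 S, C14 S, C25 S | O=C1O[C@H]2[C@H](O[Si](C)(C)C(C)(C)C)[C@@H](C)CCC[C@](C)(O[Si](CC)(CC)CC)/C=C\C/C(C)=C/C[C@H]2C1=C | intermediate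
28 | deoxy target: (17Z,20E)-diene diol with α-methylene lactone; C6 R, C7 R, C9 S, C14 S, C25 S | O=C1O[C@H]2[C@H](O)[C@@H](C)CCC[C@](C)(O)/C=C\C/C(C)=C/C[C@H]2C1=C | intermediate
29 | CNP0304380.1: cis-fused α-methylene lactone, (20R,23R)-oxirane, (17Z)-alkene; C6 R, C7 R, C9 S, C14 S, C25 S | C=C1C(=O)O[C@H]2[C@H](O)[C@@H](C)CCC[C@](C)(O)/C=C\C[C@@]3(C)O[C@@H]3C[C@@H]12 | target

## Step count and risks

Total step count: 21. Longest linear sequence: 20 steps (steps 1–8 and 10–21; step 9 is a one-step side branch).

Least certain steps: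

Step 13 (key step). Methyl could be transferred in place of alkenyl if AlMe3 is not fully removed. The aluminium alkoxide could deprotonate the butenolide at C6 or move the new skipped diene into conjugation. A slow transmetalation would leave the allyl-palladium species time to decompose. Fallback, from 15 back to 18: the same carboalumination of 15 is quenched with I2 to give (E)-3-iodo-2-methylprop-2-en-1-ol F1. This is converted with (Bu3Sn)2 and PdCl2(PPh3)2 (cat.) into (E)-2-methyl-3-(tributylstannyl)prop-2-en-1-ol F2, a purified, neutral alkenyl donor. Stille coupling of F2 with 14 (Pd2(dba)3, AsPh3, THF) should then give 18 without any aluminium reagent touching the butenolide.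

Step 10. The Felkin preference of an α-methyl aldehyde is modest, so facial discrimination at C7 could be poor, and the syn preference at C6/C7 could be eroded. Fallback, from 9 back to 13, replaces substrate control by auxiliary control. (S)-4-Benzyloxazolidin-2-one is acylated with (4-methoxybenzyloxy)acetyl chloride to the glycolate imide F3. Its boron enolate (Bu2BOTf, Et3N) adds to 9 in an Evans syn aldol to give adduct F4. Transamination (MeONHMe·HCl, AlMe3) gives the Weinreb amide F5, and silylation (t-BuMe2SiOTf, 2,6-lutidine) gives F6. MeMgBr gives the methyl ketone F7, and DDQ frees the α-hydroxy ketone F8. Ph3P=C=C=O then acylates the hydroxyl and closes the butenolide by intramolecular Wittig reaction to 13.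

Step 12. Hydrogen abstraction could compete at the tertiary C6–H, a second bromination could occur, or HBr could remove the triethylsilyl group. Fallback, from 9 back to 14, carries the C24 oxygen from the start. Commercial 4-(hydroxymethyl)furan-2(5H)-one (OCC1=CC(=O)OC1) is protected with 4-methoxybenzyl trichloroacetimidate and camphorsulfonic acid (cat.) as the ether F9. It is silylated (t-BuMe2SiOTf, Et3N) to the silyloxyfuran F10, which is added to 9 with BF3·OEt2 to give the aldol adduct F11. Silylation at O8 gives F12, DDQ gives the allylic alcohol F13, and CBr4/PPh3 gives 14.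

Step 17. Intermolecular coupling could lead to oligomers, attack at C23 (SN2′) would give a twelve-membered ring, and traces of oxygen would cause oxidative alkyne dimerisation. Fallback, from 20 back to 23: 20 is stannylated at the alkyne with Bu3SnNMe2 (methanol work-up) to the alkynylstannane alcohol F14. CBr4/PPh3 with 2,6-lutidine gives the alkynylstannane allylic bromide F15. An intramolecular Stille coupling (Pd2(dba)3, AsPh3, THF, 50 °C, high dilution) then closes C18–C19 to 23.

Step 21. The conformation of ring A could oppose the catalyst, giving poor facial selectivity. The enoate could suffer hydroxide addition or lactone hydrolysis at the buffered basic pH, and the Z alkene could be oxidised. Fallback, from 27 back to 29, inverts the facial outcome of direct oxygen transfer by way of a halohydrin. NBS in aqueous THF gives, by anti opening of the bromonium ion at the tertiary C20, the bromohydrin F16. Ag2O in THF closes it with inversion at C23 to the bis-silyl epoxide F17, with oxygen on the face opposite to the one the electrophile attacked. Bu4NF buffered with AcOH then removes both silyl groups to give 29.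

## Further compounds

F1 | step 13 | (E)-3-iodo-2-methylprop-2-en-1-ol | OC/C(C)=C/I
F2 | step 13 | (E)-2-methyl-3-(tributylstannyl)prop-2-en-1-ol | OC/C(C)=C/[Sn](CCCC)(CCCC)CCCC
F3 | step 10 | (4S)-4-benzyl-3-[(4-methoxybenzyloxy)acetyl]oxazolidin-2-one | O=C(COCc1ccc(OC)cc1)N1[C@@H](Cc2ccccc2)COC1=O
F4 | step 10 | Evans syn aldol adduct of F3 and 9 (C6 4-methoxybenzyl ether, C7 hydroxyl, acyl oxazolidinone at C25) | O=C([C@@H](OCc1ccc(OC)cc1)[C@H](O)[C@@H](C)CCC[C@](C)(O[Si](CC)(CC)CC)C#C[Si](C)(C)C)N1[C@@H](Cc2ccccc2)COC1=O
F5 | step 10 | N-methoxy-N-methyl amide from F4 | CON(C)C(=O)[C@@H](OCc1ccc(OC)cc1)[C@H](O)[C@@H](C)CCC[C@](C)(O[Si](CC)(CC)CC)C#C[Si](C)(C)C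
F6 | step 10 | C7 tert-butyldimethylsilyl ether of F5 | CON(C)C(=O)[C@@H](OCc1ccc(OC)cc1)[C@H](O[Si](C)(C)C(C)(C)C)[C@@H](C)CCC[C@](C)(O[Si](CC)(CC)CC)C#C[Si](C)(C)C
F7 | step 10 | methyl ketone from F6 (C25 ketone, C24 methyl) | CC(=O)[C@@H](OCc1ccc(OC)cc1)[C@H](O[Si](C)(C)C(C)(C)C)[C@@H](C)CCC[C@](C)(O[Si](CC)(CC)CC)C#C[Si](C)(C)C
F8 | step 10 | α-hydroxy ketone from F7 (free C6 hydroxyl) | CC(=O)[C@@H](O)[C@H](O[Si](C)(C)C(C)(C)C)[C@@H](C)CCC[C@](C)(O[Si](CC)(CC)CC)C#C[Si](C)(C)C
F9 | step 12 | 4-[(4-methoxybenzyloxy)methyl]furan-2(5H)-one | COc1ccc(COCC2=CC(=O)OC2)cc1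
F10 | step 12 | tert-butyl({4-[(4-methoxybenzyloxy)methyl]furan-2-yl}oxy)dimethylsilane | COc1ccc(COCc2coc(O[Si](C)(C)C(C)(C)C)c2)cc1
F11 | step 12 | aldol adduct of F10 and 9 (analogue of 12 with C24 4-methoxybenzyloxy) | O=C1O[C@@H]([C@H](O)[C@@H](C)CCC[C@](C)(O[Si](CC)(CC)CC)C#C[Si](C)(C)C)C(COCc2ccc(OC)cc2)=C1
F12 | step 12 | C7 tert-butyldimethylsilyl ether of F11 | O=C1O[C@@H]([C@H](O[Si](C)(C)C(C)(C)C)[C@@H](C)CCC[C@](C)(O[Si](CC)(CC)CC)C#C[Si](C)(C)C)C(COCc2ccc(OC)cc2)=C1
F13 | step 12 | 4-(hydroxymethyl)butenolide (analogue of 14 with C24 hydroxyl) | O=C1O[C@@H]([C@H](O[Si](C)(C)C(C)(C)C)[C@@H](C)CCC[C@](C)(O[Si](CC)(CC)CC)C#C[Si](C)(C)C)C(CO)=C1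
F14 | step 17 | C18 tributylstannyl alkyne of 20 | O=C1O[C@@H]([C@H](O[Si](C)(C)C(C)(C)C)[C@@H](C)CCC[C@](C)(O[Si](CC)(CC)CC)C#C[Sn](CCCC)(CCCC)CCCC)[C@@H](C/C=C(\C)CO)C1
F15 | step 17 | C18 tributylstannyl alkyne of 21 | O=C1O[C@@H]([C@H](O[Si](C)(C)C(C)(C)C)[C@@H](C)CCC[C@](C)(O[Si](CC)(CC)CC)C#C[Sn](CCCC)(CCCC)CCCC)[C@@H](C/C=C(\C)CBr)C1
F16 | step 21 | bromohydrin of 27 (C20 hydroxyl, C23 bromide) | O=C1O[C@H]2[C@H](O[Si](C)(C)C(C)(C)C)[C@@H](C)CCC[C@](C)(O[Si](CC)(CC)CC)/C=C\C[C@@](C)(O)[C@@H](Br)C[C@H]2C1=C
F17 | step 21 | bis-silyl ether of 29 | O=C1O[C@H]2[C@H](O[Si](C)(C)C(C)(C)C)[C@@H](C)CCC[C@](C)(O[Si](CC)(CC)CC)/C=C\C[C@@]3(C)O[C@@H]3C[C@H]2C1=C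
A1 | alternative 1 | deoxy target C7 4-methoxybenzyl ether (product of the carbonylation) | C=C1C(=O)O[C@H]2[C@H](OCc3ccc(OC)cc3)[C@@H](C)CCC[C@](C)(O)/C=C\C/C(C)=C/C[C@@H]12
A2 | alternative 1 | macrocyclic homopropargylic alcohol (C6 hydroxyl, C25 ethynyl) | O[C@H]1[C@H](OCc2ccc(OC)cc2)[C@@H](C)CCC[C@](C)(O)/C=C\C/C(C)=C/C[C@H]1C#C
A3 | alternative 2 | fourteen-membered C12 sulfone with free C14 hydroxyl (C12 epimers) | O=S(=O)(c1ccccc1)C4C[C@H](C)[C@H]2OC(C)(C)O[C@@H]2[C@H](C(=C)CO[Si](C)(C)C(C)(C)C)C/C=C(\C)C/C=C\[C@@](C)(O)C4
A4 | alternative 2 | acyclic C12 phenyl sulfone with C13–C14 terminal epoxide | O=S(=O)(c1ccccc1)CC[C@H](C)[C@H]2OC(C)(C)O[C@@H]2[C@H](C(=C)CO[Si](C)(C)C(C)(C)C)C/C=C(\C)C/C=C\[C@]3(C)CO3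
A5 | alternative 3 | macrocyclic butenolide with C6 and C7 set, C14 triethylsilyl ether | O=C1O[C@H]2[C@H](O)[C@@H](C)CCC[C@](C)(O[Si](CC)(CC)CC)/C=C\C/C(C)=C/CC2=C1
A6 | alternative 3 | seco C7 aldehyde with a 2-(tert-butyldimethylsilyloxy)furan joined through C24 | O=C[C@@H](C)CCC[C@](C)(O[Si](CC)(CC)CC)/C=C\C/C(C)=C/Cc1coc(O[Si](C)(C)C(C)(C)C)c1
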